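**Strategy.** Ring B is closed last, between the two ring methylenes C6 and C7 (labdane numbering), by a carbonyl-ene reaction of type 2. In one operation a ring-A C6 aldehyde and the isopropenyl group on C9 give the C6–C7 bond and the exocyclic C8=C17 methylene, because the homoallylic array C6–C7–C8(=C17) of ring B is an ene retron; the C6 hydroxyl left behind is removed afterwards. The precursor is a monocyclic ring-A aldehyde, made by an anionic oxy-Cope rearrangement that transfers a linalool-derived allyl unit from C6 to C10, sets C9 and C10 through a chair transition state and, on protonation of the enolate, the cis hydrogen at C5.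

Key step: step 11

Remark: locants are labdane numbers; the target is read as (4S,5S,9S,10R,13R), i.e. cis A/B fusion with H-5, the C10 methyl and the C4 carboxyl on one face; (R)-linalool and tert-butyl 2-oxocyclohexane-1-carboxylate are taken as purchasable.

**Route**

Step 1
Reactants: 1 (R)-(−)-linalool
Product: 2 (3R)-3,7-dimethyl-3-(triethylsilyloxy)octa-1,6-diene
Conditions: Et3SiOTf, 2,6-lutidine, CH2Cl2, −78 → 0 °C
Reagents that add atoms: triethylsilyl trifluoromethanesulfonate CC[Si](CC)(CC)OS(=O)(=O)C(F)(F)F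
Why: A silyl triflate with a hindered pyridine base silylates the tertiary allylic alcohol without ionising it, so the C13 stereocentre taken from the chiral pool is carried through unchanged.

Step 2
Reactants: 2 (3R)-3,7-dimethyl-3-(triethylsilyloxy)octa-1,6-diene
Product: 3 (2E,6R)-2,6-dimethyl-6-(triethylsilyloxy)octa-2,7-dien-1-ol
Conditions: SeO2 (0.5 equiv), t-BuOOH, salicylic acid (cat.), CH2Cl2, rt
Reagents that add atoms: tert-butyl hydroperoxide CC(C)(C)OO (oxygen source, relayed by catalytic selenium dioxide O=[Se]=O)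
Why: Riley allylic oxidation (ene reaction with SeO2, then a [2,3] shift) attacks the electron-rich trisubstituted alkene at its E-methyl group and should give the (E)-allylic alcohol, while the vinyl group, which has no allylic hydrogen, is left alone.

Step 3
Reactants: 3 (2E,6R)-2,6-dimethyl-6-(triethylsilyloxy)octa-2,7-dien-1-ol
Product: 5 tributyl[(2E,6R)-2,6-dimethyl-6-(triethylsilyloxy)octa-2,7-dien-1-yl]stannane, via allylic mesylate 4 (not isolated)
Conditions: MsCl, Et3N, THF, −40 °C; then Bu3SnLi (from Bu3SnH and LiN(i-Pr)2), −78 → 0 °C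
Reagents that add atoms: tributylstannyllithium [Li][Sn](CCCC)(CCCC)CCCC
Why: The primary allylic mesylate made in situ is displaced in an SN2 reaction by the soft stannyl anion at the unhindered CH2 carbon, which keeps the E geometry and gives the allylstannane for the fragment coupling.

Step 4
Reactants: 6 tert-butyl 2-oxocyclohexane-1-carboxylate
Product: 7 tert-butyl (1S)-1-methyl-2-oxocyclohexane-1-carboxylate
Conditions: MeI, CsOH·H2O, chiral C2-symmetric N-spiro binaphthyl quaternary ammonium bromide (1 mol%), toluene, −40 °C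
Reagents that add atoms: iodomethane CI
Why: Asymmetric phase-transfer alkylation methylates the β-keto ester enolate inside a tight ion pair with the chiral ammonium cation, which shields one enolate face and sets the quaternary C4 stereocentre (S); the bulky tert-butyl ester is the substrate class this catalysis handles best.

Step 5
Reactants: 7 tert-butyl (1S)-1-methyl-2-oxocyclohexane-1-carboxylate
Product: 8 tert-butyl (1S)-1,3-dimethyl-2-oxocyclohexane-1-carboxylate (both C3 epimers)
Conditions: LiN(i-Pr)2, THF, −78 °C; MeI, −78 → 0 °C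
Reagents that add atoms: iodomethane CI
Why: The ketone can enolise only toward C10, so enolate alkylation introduces the C20 methyl regiospecifically; the configuration at C10 is irrelevant because this carbon becomes sp2 in step 6.

Step 6
Reactants: 8 tert-butyl (1S)-1,3-dimethyl-2-oxocyclohexane-1-carboxylate
Product: 9 tert-butyl (1S)-1,3-dimethyl-2-(trifluoromethylsulfonyloxy)cyclohex-2-ene-1-carboxylate
Conditions: KN(SiMe3)2, THF, −78 °C; PhNTf2, −78 → 0 °C
Reagents that add atoms: N-phenylbis(trifluoromethanesulfonimide) O=S(=O)(N(c1ccccc1)S(=O)(=O)C(F)(F)F)C(F)(F)F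
Why: Deprotonation of the one remaining α-hydrogen gives the tetrasubstituted potassium enolate, which is O-sulfonylated to the enol triflate, the only regioisomer possible since C4 is quaternary.

Step 7
Reactants: 9 tert-butyl (1S)-1,3-dimethyl-2-(trifluoromethylsulfonyloxy)cyclohex-2-ene-1-carboxylate; 5 tributyl[(2E,6R)-2,6-dimethyl-6-(triethylsilyloxy)octa-2,7-dien-1-yl]stannane
Product: 10 tert-butyl (4S,8E,13R)-6-oxo-13-(triethylsilyloxy)-9,10-secolabda-5(10),8,14-trien-19-oate
Conditions: Pd(PPh3)4 (5 mol%), LiCl, CO (3 atm), THF, 55 °C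
Reagents that add atoms: carbon monoxide [C-]#[O+]
Why: Carbonylative Stille coupling (oxidative addition of the enol triflate to zerovalent palladium, CO insertion, transmetalation of the allylstannane at its CH2 terminus, reductive elimination) joins the fragments through the new C5–C6 and C6–C7 bonds with CO as C6, a coupling known for equally hindered 2,6,6-trisubstituted cyclohexenyl triflates.

Step 8
Reactants: 10 tert-butyl (4S,8E,13R)-6-oxo-13-(triethylsilyloxy)-9,10-secolabda-5(10),8,14-trien-19-oate
Product: 12 (4S,6S,8E,13R)-13-(triethylsilyloxy)-9,10-secolabda-5(10),8,14-trien-19,6-olide, via hydroxy ester 11 (not isolated)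
Conditions: (R)-2-methyl-CBS-oxazaborolidine (0.5 equiv), BH3·SMe2, toluene, −30 °C; MeOH; then KOt-Bu (0.1 equiv), THF, 0 °C
Reagents that add atoms: none
Why: Corey–Bakshi–Shibata reduction (cyclohexenyl as the large group, the allylic CH2 as the small one) should set the 6S carbinol, and catalytic alkoxide then closes the γ-lactone onto the neighbouring ester by acyl–oxygen exchange (C6–O untouched), a temporary ring that keeps the alkoxide of the next step from being consumed by the ester.

Step 9
Reactants: 12 (4S,6S,8E,13R)-13-(triethylsilyloxy)-9,10-secolabda-5(10),8,14-trien-19,6-olide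
Product: 15 (4S,5S,9S,10R,13R)-6-oxo-13-(triethylsilyloxy)-6,7-secolabda-7,14-dien-19-oic acid, via dipotassium alkoxide carboxylate 13 (not isolated), via dipotassium enolate carboxylate 14 (not isolated)
Conditions: KOH, THF–H2O, rt; evaporation, azeotropic drying (toluene); KN(SiMe3)2, 18-crown-6, THF, 0 → 45 °C; AcOH, −78 °C
Reagents that add atoms: potassium hydroxide [K+].[OH-]
Why: Hydroxide opens the lactone and the potassium alkoxide then undergoes the anionic oxy-Cope [3,3] rearrangement through a chair transition state in which allylic 1,3-strain with the cis C20 methyl forces the C6 hydrogen axial and the E alkene places C11 equatorial, so the 6S centre is relayed into 9S and 10R while the C6–C7 tether breaks; the enolate is then protonated at C5 from the face opposite the bulky C9 branch, the face from which the neighbouring C19 carboxylic acid can also deliver the proton, to give the cis (5S) aldehyde.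

Step 10
Reactants: 15 (4S,5S,9S,10R,13R)-6-oxo-13-(triethylsilyloxy)-6,7-secolabda-7,14-dien-19-oic acid
Product: 16 2-(trimethylsilyl)ethyl (4S,5S,9S,10R,13R)-6-oxo-13-(triethylsilyloxy)-6,7-secolabda-7,14-dien-19-oate
Conditions: Me3SiCH2CH2OH, PPh3, i-PrO2CN=NCO2i-Pr, THF, 0 °C → rt
Reagents that add atoms: 2-(trimethylsilyl)ethanol C[Si](C)(C)CCO
Why: Mitsunobu esterification activates the alcohol and not the hindered neopentyl carboxyl group, so the carboxylate only attacks a primary carbon; the fluoride-labile ester avoids any later nucleophilic attack at C19 and the near-neutral conditions spare the epimerisable C5 aldehyde.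

Step 11
Reactants: 16 2-(trimethylsilyl)ethyl (4S,5S,9S,10R,13R)-6-oxo-13-(triethylsilyloxy)-6,7-secolabda-7,14-dien-19-oate
Product: 17 2-(trimethylsilyl)ethyl (4S,5S,9S,10R,13R)-6-hydroxy-13-(triethylsilyloxy)-5β-labda-8(17),14-dien-19-oate (C6 configuration not assigned)
Conditions: Me2AlCl (2 equiv), CH2Cl2, −78 → −30 °C; aq. potassium sodium tartrate
Reagents that add atoms: none
Why: Me2AlCl binds the aldehyde oxygen and the activated C6 carbonyl (enophile) is attacked by the terminal CH2 (C7) of the C9 isopropenyl group (ene) while a hydrogen of the C17 methyl passes to oxygen through a six-centre array, so the C6–C7 bond forms and the π bond moves to the exocyclic C8=C17 position in the same event; the closest known reaction type is the Lewis-acid-promoted intramolecular carbonyl-ene reaction of type 2 (ene tethered through its central carbon), the standard entry to 3-methylenecyclohexanols. Ring B closes in a 6-exo-trig sense at the carbonyl (the C=O stays outside the new ring) and endo with respect to the ene double bond, through a chair-like bicyclic transition state. The only new stereocentre, the C6 carbinol, is of no consequence because its oxygen is removed in steps 12 and 13, whereas the cis ring fusion follows from the substrate: C6 and the C9 branch already stand cis on ring A at C5 and C10, so closure can only give the cis-decalin. The step needs site selectivity (the 1,1-disubstituted isopropenyl alkene reacts, the distant and less nucleophilic C14=C15 vinyl cannot reach the aldehyde), hydrogen transfer from the methyl group and not from C9–H (secured by the type 2 geometry, in which the tether hydrogen cannot reach the oxygen) and retention of C5, which is protected by the low temperature and by the two quaternary neighbours that hinder enolisation. Me2AlCl also scavenges protons, so the polarised intermediate should not go on to chloride capture or double-bond migration.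

Step 12
Reactants: 17 2-(trimethylsilyl)ethyl (4S,5S,9S,10R,13R)-6-hydroxy-13-(triethylsilyloxy)-5β-labda-8(17),14-dien-19-oate
Product: 18 2-(trimethylsilyl)ethyl (4S,5S,9S,10R,13R)-6-(phenoxythiocarbonyloxy)-13-(triethylsilyloxy)-5β-labda-8(17),14-dien-19-oate
Conditions: PhOC(S)Cl, pyridine, DMAP (cat.), CH2Cl2, rt
Reagents that add atoms: O-phenyl chlorothionoformate S=C(Cl)Oc1ccccc1
Why: Acylation of the secondary C6 alcohol under nucleophilic catalysis gives the thionocarbonate needed for Barton–McCombie deoxygenation under non-basic conditions, so no alkoxide is formed that could lactonise onto the C19 ester.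

Step 13
Reactants: 18 2-(trimethylsilyl)ethyl (4S,5S,9S,10R,13R)-6-(phenoxythiocarbonyloxy)-13-(triethylsilyloxy)-5β-labda-8(17),14-dien-19-oate
Product: 19 2-(trimethylsilyl)ethyl (4S,5S,9S,10R,13R)-13-(triethylsilyloxy)-5β-labda-8(17),14-dien-19-oate
Conditions: Bu3SnH, AIBN (cat.), toluene, 90 °C
Reagents that add atoms: none
Why: Barton–McCombie deoxygenation: the stannyl radical adds to the thiocarbonyl sulfur, β-scission gives the secondary C6 radical, and this abstracts hydrogen from Bu3SnH faster than the homoallyl radical can rearrange, which removes the oxygen that served the ring closure without touching any stereocentre.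

Step 14
Reactants: 19 2-(trimethylsilyl)ethyl (4S,5S,9S,10R,13R)-13-(triethylsilyloxy)-5β-labda-8(17),14-dien-19-oate
Product: 20 (4S,5S,9S,10R,13R)-13-hydroxy-5β-labda-8(17),14-dien-19-oic acid
Conditions: Bu4NF (excess), THF, rt; aq. NH4Cl then dilute HCl
Reagents that add atoms: none
Why: Fluoride attacks silicon only: the 2-(trimethylsilyl)ethyl ester fragments to carboxylate, ethene and Me3SiF and the triethylsilyl ether is cleaved, so the hindered C19 carbonyl never has to be attacked by a nucleophile.

Step 15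
Reactants: 20 (4S,5S,9S,10R,13R)-13-hydroxy-5β-labda-8(17),14-dien-19-oic acid
Product: 21 (4S,5S,9S,10R,13R)-13-acetoxy-5β-labda-8(17),14-dien-19-oic acid
Conditions: Ac2O, DMAP, Et3N, CH2Cl2, 35 °C; then THF–aq. NaHCO3, acidify to pH 4
Reagents that add atoms: acetic anhydride CC(=O)OC(C)=O
Why: DMAP-catalysed acyl transfer acetylates the tertiary allylic alcohol without ionisation (C13 retained), and the mixed anhydride formed at the hindered carboxyl group is hydrolysed at its acetyl carbonyl in the bicarbonate work-up to return the free acid.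

**Compound list**

1 | (R)-(−)-linalool, (3R)-3,7-dimethylocta-1,6-dien-3-ol | C=C[C@@](C)(CCC=C(C)C)O | starting material
2 | (3R)-3,7-dimethyl-3-(triethylsilyloxy)octa-1,6-diene | C=C[C@@](C)(CCC=C(C)C)O[Si](CC)(CC)CC | intermediate
3 | (2E,6R)-2,6-dimethyl-6-(triethylsilyloxy)octa-2,7-dien-1-ol | C=C[C@@](C)(CC/C=C(\C)CO)O[Si](CC)(CC)CC | intermediate
4 | (2E,6R)-2,6-dimethyl-6-(triethylsilyloxy)octa-2,7-dien-1-yl methanesulfonate | C=C[C@@](C)(CC/C=C(\C)COS(C)(=O)=O)O[Si](CC)(CC)CC | intermediate
5 | tributyl[(2E,6R)-2,6-dimethyl-6-(triethylsilyloxy)octa-2,7-dien-1-yl]stannane | C=C[C@@](C)(CC/C=C(\C)C[Sn](CCCC)(CCCC)CCCC)O[Si](CC)(CC)CC | intermediate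
6 | tert-butyl 2-oxocyclohexane-1-carboxylate | O=C1CCCCC1C(=O)OC(C)(C)C | starting material
7 | tert-butyl (1S)-1-methyl-2-oxocyclohexane-1-carboxylate | O=C1CCCC[C@]1(C)C(=O)OC(C)(C)C | intermediate
8 | tert-butyl (1S)-1,3-dimethyl-2-oxocyclohexane-1-carboxylate (both C3 epimers) | CC1CCC[C@](C)(C(=O)OC(C)(C)C)C1=O | intermediate
9 | tert-butyl (1S)-1,3-dimethyl-2-(trifluoromethylsulfonyloxy)cyclohex-2-ene-1-carboxylate | CC1=C(OS(=O)(=O)C(F)(F)F)[C@@](C)(C(=O)OC(C)(C)C)CCC1 | intermediate
10 | tert-butyl (4S,8E,13R)-6-oxo-13-(triethylsilyloxy)-9,10-secolabda-5(10),8,14-trien-19-oate | C=C[C@@](C)(CC/C=C(\C)CC(=O)C1=C(C)CCC[C@]1(C)C(=O)OC(C)(C)C)O[Si](CC)(CC)CC | intermediate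
11 | tert-butyl (4S,6S,8E,13R)-6-hydroxy-13-(triethylsilyloxy)-9,10-secolabda-5(10),8,14-trien-19-oate | C=C[C@@](C)(CC/C=C(\C)C[C@H](O)C1=C(C)CCC[C@]1(C)C(=O)OC(C)(C)C)O[Si](CC)(CC)CC | intermediate
12 | (4S,6S,8E,13R)-13-(triethylsilyloxy)-9,10-secolabda-5(10),8,14-trien-19,6-olide | C=C[C@@](C)(CC/C=C(\C)C[C@@H]1OC(=O)[C@@]2(C)CCCC(C)=C12)O[Si](CC)(CC)CC | intermediate
13 | dipotassium (4S,6S,8E,13R)-6-oxido-13-(triethylsilyloxy)-9,10-secolabda-5(10),8,14-trien-19-oate | C=C[C@@](C)(CC/C=C(\C)C[C@H]([O-])C1=C(C)CCC[C@]1(C)C(=O)[O-])O[Si](CC)(CC)CC.[K+].[K+] | intermediate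
14 | dipotassium C5=C6 enolate 19-carboxylate corresponding to 15 (4S,9S,10R,13R) | C=C[C@@](C)(CC[C@@H](C(C)=C)[C@@]1(C)CCC[C@](C)(C(=O)[O-])C1=C[O-])O[Si](CC)(CC)CC.[K+].[K+] | intermediate
15 | (4S,5S,9S,10R,13R)-6-oxo-13-(triethylsilyloxy)-6,7-secolabda-7,14-dien-19-oic acid | C=C[C@@](C)(CC[C@@H](C(C)=C)[C@@]1(C)CCC[C@](C)(C(=O)O)[C@H]1C=O)O[Si](CC)(CC)CC | intermediate
16 | 2-(trimethylsilyl)ethyl (4S,5S,9S,10R,13R)-6-oxo-13-(triethylsilyloxy)-6,7-secolabda-7,14-dien-19-oate | C=C[C@@](C)(CC[C@@H](C(C)=C)[C@@]1(C)CCC[C@](C)(C(=O)OCC[Si](C)(C)C)[C@H]1C=O)O[Si](CC)(CC)CC | intermediate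
17 | 2-(trimethylsilyl)ethyl (4S,5S,9S,10R,13R)-6-hydroxy-13-(triethylsilyloxy)-5β-labda-8(17),14-dien-19-oate (C6 not assigned) | C=C[C@@](C)(CC[C@H]1C(=C)CC(O)[C@H]2[C@]1(C)CCC[C@]2(C)C(=O)OCC[Si](C)(C)C)O[Si](CC)(CC)CC | intermediate
18 | 2-(trimethylsilyl)ethyl (4S,5S,9S,10R,13R)-6-(phenoxythiocarbonyloxy)-13-(triethylsilyloxy)-5β-labda-8(17),14-dien-19-oate (C6 not assigned) | C=C[C@@](C)(CC[C@H]1C(=C)CC(OC(=S)Oc3ccccc3)[C@H]2[C@]1(C)CCC[C@]2(C)C(=O)OCC[Si](C)(C)C)O[Si](CC)(CC)CC | intermediate
19 | 2-(trimethylsilyl)ethyl (4S,5S,9S,10R,13R)-13-(triethylsilyloxy)-5β-labda-8(17),14-dien-19-oate | C=C[C@@](C)(CC[C@H]1C(=C)CC[C@H]2[C@]1(C)CCC[C@]2(C)C(=O)OCC[Si](C)(C)C)O[Si](CC)(CC)CC | intermediate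
20 | (4S,5S,9S,10R,13R)-13-hydroxy-5β-labda-8(17),14-dien-19-oic acid | C=C[C@@](C)(CC[C@H]1C(=C)CC[C@H]2[C@]1(C)CCC[C@]2(C)C(=O)O)O | intermediate
21 | (4S,5S,9S,10R,13R)-13-acetoxy-5β-labda-8(17),14-dien-19-oic acid | C=C[C@@](C)(CC[C@H]1C(=C)CC[C@H]2[C@]1(C)CCC[C@]2(C)C(=O)O)OC(C)=O | target

**Totals**

Total step count: 15. Longest linear sequence: 12 steps (steps 4–15 from 6, or steps 1–3 and 7–15 from 1).

**Steps most likely to fail**

1. Step 9. The homoallylic alkoxide may fragment by retro-allylation or rearrange stepwise (1,3-shift) instead of through the concerted chair. The hindered lactone may open slowly, the neighbouring carboxylate may slow the rearrangement, and the enolate may be protonated with poor facial selectivity. Fallback (C19 carried at the alcohol level, so the rearrangement runs on a simple mono-alkoxide): it sets out from 12 and returns at 20. LiAlH4 reduces the lactone to the 6,19-diol F1. t-BuMe2SiCl/imidazole silylates the primary hydroxyl selectively to the 19-silyl ether F2. KH/18-crown-6 in THF followed by AcOH at −78 °C gives the 6,7-seco aldehyde F3. Me2AlCl closes ring B to the 6-hydroxy cis-decalin F4. PhOC(S)Cl/pyridine gives the thionocarbonate F5 and Bu3SnH/AIBN the deoxygenated bis-silyl ether F6. Bu4NF gives the 13,19-diol F7, TEMPO/PhI(OAc)2 oxidises only the primary alcohol to the 19-aldehyde F8, and NaClO2/NaH2PO4/2-methylbut-2-ene gives 20.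

2. Step 11. The aluminium-bound aldehyde may enolise and epimerise C5, the cationic intermediate may capture chloride, or the new double bond may migrate into the ring. Fallback (radical addition–fragmentation instead of a polar ene reaction): it sets out from 16 and returns at 19, bypassing 17 and 18. NaBH4 gives the primary C6 alcohol F9 and CBr4/PPh3 the primary bromide F10. Ene-type chlorination of the isopropenyl group with Ca(OCl)2/CO2 gives the 2-(chloromethyl)allyl compound F11, and PhSO2Na in DMF gives the allylic sulfone F12. (Bu3Sn)2 under irradiation in benzene at 80 °C generates the C6 radical, which adds 6-endo to the CH2 terminus of the allyl sulfone and expels the sulfonyl radical to give 19 directly.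

3. Step 7. Coupling may occur without CO insertion, the allyl group may transpose during transmetalation, and the β,γ double bond may migrate into conjugation. Fallback (acyl substitution with an α-selective allylmetal): it sets out from 9 and 3 and returns at 10. Aminocarbonylation of 9 (Pd(OAc)2, Xantphos, CO, MeNHOMe·HCl, Et3N) gives the Weinreb amide F13. MsCl/LiCl converts 3 into the allylic chloride F14, and activated barium (from BaI2 and lithium biphenylide) converts this into the allylbarium chloride F15. F15 adds through its CH2 carbon to F13 at −78 °C to give 10.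

**Further compounds**

F1 | step 9 | (4S,6S,8E,13R)-13-(triethylsilyloxy)-9,10-secolabda-5(10),8,14-triene-6,19-diol | C=C[C@@](C)(CC/C=C(\C)C[C@H](O)C1=C(C)CCC[C@]1(C)CO)O[Si](CC)(CC)CC
F2 | step 9 | 19-O-tert-butyldimethylsilyl ether of F1 | C=C[C@@](C)(CC/C=C(\C)C[C@H](O)C1=C(C)CCC[C@]1(C)CO[Si](C)(C)C(C)(C)C)O[Si](CC)(CC)CC
F3 | step 9 | 19-(tert-butyldimethylsilyloxy)-13-(triethylsilyloxy)-6,7-secolabda-7,14-dien-6-al (configuration as in 16) | C=C[C@@](C)(CC[C@@H](C(C)=C)[C@@]1(C)CCC[C@](C)(CO[Si](C)(C)C(C)(C)C)[C@H]1C=O)O[Si](CC)(CC)CC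
F4 | step 9 | 19-(tert-butyldimethylsilyloxy)-13-(triethylsilyloxy)-5β-labda-8(17),14-dien-6-ol (C6 not assigned) | C=C[C@@](C)(CC[C@H]1C(=C)CC(O)[C@H]2[C@]1(C)CCC[C@]2(C)CO[Si](C)(C)C(C)(C)C)O[Si](CC)(CC)CC
F5 | step 9 | 6-O-(phenoxythiocarbonyl) derivative of F4 | C=C[C@@](C)(CC[C@H]1C(=C)CC(OC(=S)Oc3ccccc3)[C@H]2[C@]1(C)CCC[C@]2(C)CO[Si](C)(C)C(C)(C)C)O[Si](CC)(CC)CC
F6 | step 9 | 19-(tert-butyldimethylsilyloxy)-13-(triethylsilyloxy)-5β-labda-8(17),14-diene | C=C[C@@](C)(CC[C@H]1C(=C)CC[C@H]2[C@]1(C)CCC[C@]2(C)CO[Si](C)(C)C(C)(C)C)O[Si](CC)(CC)CC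
F7 | step 9 | 5β-labda-8(17),14-diene-13,19-diol | C=C[C@@](C)(CC[C@H]1C(=C)CC[C@H]2[C@]1(C)CCC[C@]2(C)CO)O
F8 | step 9 | 13-hydroxy-5β-labda-8(17),14-dien-19-al | C=C[C@@](C)(CC[C@H]1C(=C)CC[C@H]2[C@]1(C)CCC[C@]2(C)C=O)O
F9 | step 11 | 6-hydroxy analogue of 16 (primary alcohol) | C=C[C@@](C)(CC[C@@H](C(C)=C)[C@@]1(C)CCC[C@](C)(C(=O)OCC[Si](C)(C)C)[C@H]1CO)O[Si](CC)(CC)CC
F10 | step 11 | 6-bromo analogue of F9 | C=C[C@@](C)(CC[C@@H](C(C)=C)[C@@]1(C)CCC[C@](C)(C(=O)OCC[Si](C)(C)C)[C@H]1CBr)O[Si](CC)(CC)CC
F11 | step 11 | 6-bromo-17-chloro compound with a 2-(chloromethyl)allyl group on C9 | C=C[C@@](C)(CC[C@@H](C(=C)CCl)[C@@]1(C)CCC[C@](C)(C(=O)OCC[Si](C)(C)C)[C@H]1CBr)O[Si](CC)(CC)CC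
F12 | step 11 | 6-bromo compound with a 2-(phenylsulfonylmethyl)allyl group on C9 | C=C[C@@](C)(CC[C@@H](C(=C)CS(=O)(=O)c2ccccc2)[C@@]1(C)CCC[C@](C)(C(=O)OCC[Si](C)(C)C)[C@H]1CBr)O[Si](CC)(CC)CC
F13 | step 7 | tert-butyl (1S)-2-[methoxy(methyl)carbamoyl]-1,3-dimethylcyclohex-2-ene-1-carboxylate | CC1=C(C(=O)N(C)OC)[C@@](C)(C(=O)OC(C)(C)C)CCC1
F14 | step 7 | (3R,6E)-8-chloro-3,7-dimethyl-3-(triethylsilyloxy)octa-1,6-diene | C=C[C@@](C)(CC/C=C(\C)CCl)O[Si](CC)(CC)CC
F15 | step 7 | [(2E,6R)-2,6-dimethyl-6-(triethylsilyloxy)octa-2,7-dien-1-yl]barium chloride | C=C[C@@](C)(CC/C=C(\C)C[Ba]Cl)O[Si](CC)(CC)CC
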